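**Plan**

Numbering used throughout: oxolane O1, C2 (4-hydroxyphenyl), C3 (bears C9H2OAc), C4 (bears C7'H(OAc)-anisyl), C5H2. O1 lies between the benzylic methine C2 and the bare methylene C5. Removing O1 and joining C2 to C5 contracts the oxolane to the carbocycle C5–C2–C3–C4, a 2-aryl-3-(oxymethyl)cyclobutanone with C5 as the carbonyl carbon.
Retrosynthetic cuts, in order: acetate/phenol adjustments; O1–C5 (C5 back to a lactone carbonyl); C4–C7' (aldol); O1 excised from between C2 and C5 (Baeyer–Villiger); C4–C5 and C2–C3 together ([2+2] of an arylketeniminium ion with an allyl ether).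
Forward: the four-membered ring is made first and enlarged by oxygen insertion to the γ-lactone. The anisyl carbinol arm is added at C4, and the lactone becomes the oxolane by reduction and re-closure of O1 onto C5. Desilylation, peracetylation and release of the phenol finish the route.
Stereochemistry: C3 comes from a C2-symmetric (2R,5R)-2,5-dimethylpyrrolidine auxiliary. C2 comes from equilibration to the 2,3-trans ketone followed by stereoretentive migration. C4 comes from enolate attack anti to the C3 arm, and C7' from a syn-selective potassium-enolate aldol.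

Key step: step 6

Assumption: the (2R,5R)-amine is taken to give the (3R)-cycloadduct, following the quadrant model stated at step 4; both antipodes of the amine are commercial, so a reversed sense of induction would be met by using the mirror-image amine with nothing else changed.

Step 1
Reactants: 1 4-hydroxyphenylacetic acid
Product: 3 2-[4-(triisopropylsilyloxy)phenyl]acetic acid, via bis-silyl ester 2 (not isolated)
Conditions: TIPSCl (2.2 equiv), imidazole, DMF, rt; then K2CO3, THF–MeOH–H2O, rt, work-up at pH 4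
Reagents that add atoms: triisopropylsilyl chloride (TIPSCl), CC(C)[Si](Cl)(C(C)C)C(C)C
Why: Exhaustive imidazole-mediated silylation of phenol and acid is followed by mild carbonate hydrolysis, which cleaves only the much more labile silyl ester and leaves the hindered aryl silyl ether; no stereocentre is involved.

Step 2
Reactants: 3 2-[4-(triisopropylsilyloxy)phenyl]acetic acid; 4 (2R,5R)-2,5-dimethylpyrrolidine
Product: 6 1-[(2R,5R)-2,5-dimethylpyrrolidin-1-yl]-2-[4-(triisopropylsilyloxy)phenyl]ethan-1-one, via acid chloride 5 (not isolated)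
Conditions: (COCl)2, DMF (cat.), CH2Cl2, 0 °C → rt; then 4, Et3N, CH2Cl2, 0 °C
Reagents that add atoms: none
Why: Acid chloride formation under Vilsmeier catalysis followed by N-acylation overcomes the hindrance of the α,α'-branched amine, whose two stereocentres are untouched, and the aryl silyl ether tolerates the HCl released.

Step 3
Reactants: 7 allyl alcohol
Product: 8 allyl triisopropylsilyl ether (3-(triisopropylsilyloxy)prop-1-ene)
Conditions: TIPSCl, imidazole, CH2Cl2, rt
Reagents that add atoms: triisopropylsilyl chloride (TIPSCl), CC(C)[Si](Cl)(C(C)C)C(C)C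
Why: This is a standard O-silylation, and the bulky silyl group lowers the Lewis basicity of the allylic oxygen toward Tf2O and the keteniminium ion and later resists migration between neighbouring oxygens.

Step 4
Reactants: 6 1-[(2R,5R)-2,5-dimethylpyrrolidin-1-yl]-2-[4-(triisopropylsilyloxy)phenyl]ethan-1-one; 8 allyl triisopropylsilyl ether
Product: 11 (3R)-2-[4-(triisopropylsilyloxy)phenyl]-3-[(triisopropylsilyloxy)methyl]cyclobutan-1-one as a mixture of C2 epimers, via keteniminium triflate 9 (not isolated), via cyclobutaniminium triflate 10 (not isolated)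
Conditions: Tf2O, 2,4,6-collidine, 8 (3 equiv), ClCH2CH2Cl, 0 → 60 °C; then H2O–CH2Cl2, 40 °C
Reagents that add atoms: water, O
Why: In this keteniminium–alkene [2+2] cycloaddition (Ghosez cyclobutanone synthesis) the electrophilic central carbon (future C5) takes the terminal CH2 of 8 (future C4), charge builds on the internal carbon (future C3), which closes onto C2 and so places the oxymethyl arm next to the aryl-bearing carbon, while the alkene approaches anti to the aryl group through the quadrant left free of a methyl group by the C2-symmetric pyrrolidine, which sets C3 as R and leaves C2 to step 5.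

Step 5
Reactants: 11 (3R)-2-[4-(triisopropylsilyloxy)phenyl]-3-[(triisopropylsilyloxy)methyl]cyclobutan-1-one (C2 epimers)
Product: 12 (2R,3R)-2-[4-(triisopropylsilyloxy)phenyl]-3-[(triisopropylsilyloxy)methyl]cyclobutan-1-one (2,3-trans)
Conditions: DBU (0.1 equiv), dry toluene, rt
Reagents that add atoms: none
Why: Base-catalysed enolisation (thermodynamic epimerisation) of the acidic benzylic α-carbon C2 should drain the mixture toward the less congested 2,3-trans isomer with C3 as the fixed reference, and a non-nucleophilic amidine in dry solvent avoids both ring cleavage by addition to the strained carbonyl and loss of the aryl silyl ether.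

Step 6
Reactants: 12 (2R,3R)-2-[4-(triisopropylsilyloxy)phenyl]-3-[(triisopropylsilyloxy)methyl]cyclobutan-1-one
Product: 14 (4S,5R)-5-[4-(triisopropylsilyloxy)phenyl]-4-[(triisopropylsilyloxy)methyl]oxolan-2-one (4,5-trans), via Criegee adduct 13 (not isolated)
Conditions: m-CPBA, NaHCO3, CH2Cl2, 0 °C → rt
Reagents that add atoms: 3-chloroperoxybenzoic acid (m-CPBA), OOC(=O)c1cccc(Cl)c1
Why: This is the Baeyer–Villiger oxidation of a 2-substituted cyclobutanone to a γ-butyrolactone, a long-established reaction type: the peracid adds to the strained C5 carbonyl to give adduct 13, and the C5–C2 bond, aligned antiperiplanar to the O–O bond, shifts to the proximal peroxide oxygen as 3-chlorobenzoate leaves. No ring is closed by cyclisation; the five-membered lactone arises by one-atom enlargement of the four-membered carbocycle, O1 entering between C2 and C5 so that O1–C2 and O1–C5 are formed in one event. No stereocentre is created: the migrating carbon keeps its configuration in the suprafacial 1,2-shift, so the trans C2/C3 relationship fixed in step 5 is carried into the C2–O1 bond, where C2 is no longer enolisable, and C3 is a bystander. The selectivity required is regiochemical, migration of C2 and not of the C4 methylene, and the substrate secures it because a secondary benzylic carbon with a para-silyloxy donor carries the developing positive charge far better than a primary carbon. Chemoselectivity rests on ring strain, which lets the ketone react at low temperature, where the buffered peracid should leave the mono-oxygenated arene and both silyl ethers alone.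

Step 7
Reactants: 14 (4S,5R)-5-[4-(triisopropylsilyloxy)phenyl]-4-[(triisopropylsilyloxy)methyl]oxolan-2-one; 15 4-methoxybenzaldehyde
Product: 17 (3S,4S,5R)-3-[(S)-hydroxy(4-methoxyphenyl)methyl]-5-[4-(triisopropylsilyloxy)phenyl]-4-[(triisopropylsilyloxy)methyl]oxolan-2-one, via potassium enolate 16 (not isolated)
Conditions: KN(SiMe3)2, THF–toluene, −78 °C; 15; AcOH quench at −78 °C
Reagents that add atoms: none
Why: In this aldol addition of a γ-butyrolactone enolate to an aromatic aldehyde the aldehyde meets the planar enolate on the face opposite the adjacent CH2OTIPS arm, which sets C4 trans to C3, and the weakly coordinating potassium ion favours an open antiperiplanar transition state that converts the ring-locked E(O)-enolate into the syn (erythro) aldol, (S) at C7', with the cold acidic quench freezing the kinetic aldolate.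

Step 8
Reactants: 17 (3S,4S,5R)-3-[(S)-hydroxy(4-methoxyphenyl)methyl]-5-[4-(triisopropylsilyloxy)phenyl]-4-[(triisopropylsilyloxy)methyl]oxolan-2-one
Product: 18 (1S,2R,3S,4R)-2-(hydroxymethyl)-1-(4-methoxyphenyl)-4-[4-(triisopropylsilyloxy)phenyl]-3-[(triisopropylsilyloxy)methyl]butane-1,4-diol
Conditions: LiAlH4, THF, 0 °C
Reagents that add atoms: none
Why: Hydride reduction of a lactone to the 1,4-diol breaks only the acyl C5–O1 bond, so the C2–O bond made in step 6 and all four stereocentres persist, and aluminium alkoxides at 0 °C are poorly disposed to retro-aldol cleavage or silyl migration.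

Step 9
Reactants: 18 (1S,2R,3S,4R)-2-(hydroxymethyl)-1-(4-methoxyphenyl)-4-[4-(triisopropylsilyloxy)phenyl]-3-[(triisopropylsilyloxy)methyl]butane-1,4-diol
Product: 20 (2R,3S,4R)-4-[(S)-hydroxy(4-methoxyphenyl)methyl]-2-[4-(triisopropylsilyloxy)phenyl]-3-[(triisopropylsilyloxy)methyl]oxolane, via primary tosylate 19 (not isolated)
Conditions: TsCl (1.1 equiv), Et3N, DMAP (cat.), CH2Cl2, 0 → 40 °C
Reagents that add atoms: none
Why: Selective sulfonylation of the only primary hydroxyl followed by intramolecular Williamson etherification (5-exo-tet) by the C2 hydroxyl re-forms O1–C5 at a non-stereogenic carbon, so C2 keeps its configuration, and the C7' hydroxyl can compete only through a much slower 4-exo closure to an oxetane.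

Step 10
Reactants: 20 (2R,3S,4R)-4-[(S)-hydroxy(4-methoxyphenyl)methyl]-2-[4-(triisopropylsilyloxy)phenyl]-3-[(triisopropylsilyloxy)methyl]oxolane
Product: 21 (2R,3S,4R)-2-(4-hydroxyphenyl)-3-(hydroxymethyl)-4-[(S)-hydroxy(4-methoxyphenyl)methyl]oxolane
Conditions: Bu4NF, AcOH, THF, 0 °C → rt
Reagents that add atoms: none
Why: Fluoride-induced desilylation cleaves both Si–O bonds, and the acetic acid buffer keeps the liberated phenol protonated so that opening of the para-hydroxybenzylic ether through a quinone methide, and with it epimerisation at C2, is avoided.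

Step 11
Reactants: 21 (2R,3S,4R)-2-(4-hydroxyphenyl)-3-(hydroxymethyl)-4-[(S)-hydroxy(4-methoxyphenyl)methyl]oxolane
Product: 22 (2R,3S,4R)-2-(4-acetoxyphenyl)-3-(acetoxymethyl)-4-[(S)-acetoxy(4-methoxyphenyl)methyl]oxolane
Conditions: Ac2O, pyridine, DMAP (cat.), CH2Cl2, 0 °C → rt
Reagents that add atoms: acetic anhydride, CC(=O)OC(C)=O
Why: DMAP-catalysed acylation under basic conditions esterifies the phenol, the primary hydroxyl and the secondary benzylic hydroxyl at oxygen without ionising the para-methoxybenzylic centre, so C7' is retained.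

Step 12
Reactants: 22 (2R,3S,4R)-2-(4-acetoxyphenyl)-3-(acetoxymethyl)-4-[(S)-acetoxy(4-methoxyphenyl)methyl]oxolane
Product: 23 (2R,3S,4R)-3-(acetoxymethyl)-4-[(S)-acetoxy(4-methoxyphenyl)methyl]-2-(4-hydroxyphenyl)oxolane (CNP0231272.1)
Conditions: pyrrolidine (1.1 equiv), CH2Cl2, 0 °C
Reagents that add atoms: none
Why: In this chemoselective aminolysis the aryl acetate, with its phenoxide leaving group, acylates the secondary amine far faster than either alkyl acetate, and the cold aprotic medium gives the para-methoxybenzylic acetate no opportunity to solvolyse.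

**Compound list**

1 | 4-hydroxyphenylacetic acid | OC(=O)Cc1ccc(O)cc1 | starting material
2 | triisopropylsilyl 2-[4-(triisopropylsilyloxy)phenyl]acetate | CC(C)[Si](OC(=O)Cc1ccc(O[Si](C(C)C)(C(C)C)C(C)C)cc1)(C(C)C)C(C)C | intermediate
3 | 2-[4-(triisopropylsilyloxy)phenyl]acetic acid | OC(=O)Cc1ccc(O[Si](C(C)C)(C(C)C)C(C)C)cc1 | intermediate
4 | (2R,5R)-2,5-dimethylpyrrolidine | C[C@@H]1CC[C@@H](C)N1 | starting material
5 | 2-[4-(triisopropylsilyloxy)phenyl]acetyl chloride | ClC(=O)Cc1ccc(O[Si](C(C)C)(C(C)C)C(C)C)cc1 | intermediate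
6 | 1-[(2R,5R)-2,5-dimethylpyrrolidin-1-yl]-2-[4-(triisopropylsilyloxy)phenyl]ethan-1-one | O=C(Cc1ccc(O[Si](C(C)C)(C(C)C)C(C)C)cc1)N1[C@H](C)CC[C@H]1C | intermediate
7 | allyl alcohol | C=CCO | starting material
8 | allyl triisopropylsilyl ether | C=CCO[Si](C(C)C)(C(C)C)C(C)C | intermediate
9 | (2R,5R)-2,5-dimethyl-1-{2-[4-(triisopropylsilyloxy)phenyl]ethenylidene}pyrrolidinium triflate | CC(C)[Si](Oc1ccc(C=C=[N+]2[C@H](C)CC[C@H]2C)cc1)(C(C)C)C(C)C.[O-]S(=O)(=O)C(F)(F)F | intermediate
10 | (2R,5R)-2,5-dimethyl-1-{(3R)-2-[4-(triisopropylsilyloxy)phenyl]-3-[(triisopropylsilyloxy)methyl]cyclobutylidene}pyrrolidinium triflate (C2 epimers) | C1C(=[N+]2[C@H](C)CC[C@H]2C)C(c3ccc(O[Si](C(C)C)(C(C)C)C(C)C)cc3)[C@@H]1CO[Si](C(C)C)(C(C)C)C(C)C.[O-]S(=O)(=O)C(F)(F)F | intermediate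
11 | (3R)-2-[4-(triisopropylsilyloxy)phenyl]-3-[(triisopropylsilyloxy)methyl]cyclobutan-1-one (C2 epimers) | C1C(=O)C(c2ccc(O[Si](C(C)C)(C(C)C)C(C)C)cc2)[C@@H]1CO[Si](C(C)C)(C(C)C)C(C)C | intermediate
12 | (2R,3R)-2-[4-(triisopropylsilyloxy)phenyl]-3-[(triisopropylsilyloxy)methyl]cyclobutan-1-one | C1C(=O)[C@@H](c2ccc(O[Si](C(C)C)(C(C)C)C(C)C)cc2)[C@@H]1CO[Si](C(C)C)(C(C)C)C(C)C | intermediate
13 | (2R,3R)-1-hydroxy-2-[4-(triisopropylsilyloxy)phenyl]-3-[(triisopropylsilyloxy)methyl]cyclobutyl 3-chloroperoxybenzoate (Criegee adduct, C1 undefined) | C1C(O)(OOC(=O)c2cccc(Cl)c2)[C@@H](c3ccc(O[Si](C(C)C)(C(C)C)C(C)C)cc3)[C@@H]1CO[Si](C(C)C)(C(C)C)C(C)C | intermediate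
14 | (4S,5R)-5-[4-(triisopropylsilyloxy)phenyl]-4-[(triisopropylsilyloxy)methyl]oxolan-2-one | C1C(=O)O[C@@H](c2ccc(O[Si](C(C)C)(C(C)C)C(C)C)cc2)[C@@H]1CO[Si](C(C)C)(C(C)C)C(C)C | intermediate
15 | 4-methoxybenzaldehyde | COc1ccc(C=O)cc1 | starting material
16 | potassium enolate of 14 | C1=C([O-])O[C@@H](c2ccc(O[Si](C(C)C)(C(C)C)C(C)C)cc2)[C@@H]1CO[Si](C(C)C)(C(C)C)C(C)C.[K+] | intermediate
17 | (3S,4S,5R)-3-[(S)-hydroxy(4-methoxyphenyl)methyl]-5-[4-(triisopropylsilyloxy)phenyl]-4-[(triisopropylsilyloxy)methyl]oxolan-2-one | COc1ccc([C@@H](O)[C@H]2C(=O)O[C@@H](c3ccc(O[Si](C(C)C)(C(C)C)C(C)C)cc3)[C@@H]2CO[Si](C(C)C)(C(C)C)C(C)C)cc1 | intermediate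
18 | (1S,2R,3S,4R)-2-(hydroxymethyl)-1-(4-methoxyphenyl)-4-[4-(triisopropylsilyloxy)phenyl]-3-[(triisopropylsilyloxy)methyl]butane-1,4-diol | COc1ccc([C@@H](O)[C@@H](CO)[C@@H](CO[Si](C(C)C)(C(C)C)C(C)C)[C@@H](O)c2ccc(O[Si](C(C)C)(C(C)C)C(C)C)cc2)cc1 | intermediate
19 | (2R,3S,4R)-4-hydroxy-2-[(S)-hydroxy(4-methoxyphenyl)methyl]-4-[4-(triisopropylsilyloxy)phenyl]-3-[(triisopropylsilyloxy)methyl]butyl 4-methylbenzenesulfonate | COc1ccc([C@@H](O)[C@@H](COS(=O)(=O)c3ccc(C)cc3)[C@@H](CO[Si](C(C)C)(C(C)C)C(C)C)[C@@H](O)c2ccc(O[Si](C(C)C)(C(C)C)C(C)C)cc2)cc1 | intermediate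
20 | (2R,3S,4R)-4-[(S)-hydroxy(4-methoxyphenyl)methyl]-2-[4-(triisopropylsilyloxy)phenyl]-3-[(triisopropylsilyloxy)methyl]oxolane | COc1ccc([C@@H](O)[C@H]2CO[C@@H](c3ccc(O[Si](C(C)C)(C(C)C)C(C)C)cc3)[C@@H]2CO[Si](C(C)C)(C(C)C)C(C)C)cc1 | intermediate
21 | (2R,3S,4R)-2-(4-hydroxyphenyl)-3-(hydroxymethyl)-4-[(S)-hydroxy(4-methoxyphenyl)methyl]oxolane | COc1ccc([C@@H](O)[C@H]2CO[C@@H](c3ccc(O)cc3)[C@@H]2CO)cc1 | intermediate
22 | (2R,3S,4R)-2-(4-acetoxyphenyl)-3-(acetoxymethyl)-4-[(S)-acetoxy(4-methoxyphenyl)methyl]oxolane | COc1ccc([C@@H](OC(C)=O)[C@H]2CO[C@@H](c3ccc(OC(C)=O)cc3)[C@@H]2COC(C)=O)cc1 | intermediate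
23 | (2R,3S,4R)-3-(acetoxymethyl)-4-[(S)-acetoxy(4-methoxyphenyl)methyl]-2-(4-hydroxyphenyl)oxolane (CNP0231272.1) | COc1ccc([C@@H](OC(C)=O)[C@H]2CO[C@@H](c3ccc(O)cc3)[C@@H]2COC(C)=O)cc1 | target

**Step count**

Total step count: 12.
Longest linear sequence: 11 steps (1, 2, 4 to 12) from 4-hydroxyphenylacetic acid; step 3 is a one-step branch.

**Steps most likely to fail**

1. Step 4. The allylic oxygen lowers the nucleophilicity of the alkene. Capture of the keteniminium ion may therefore be slower than its self-condensation, and the heating then needed may erode facial discrimination by the auxiliary. The fallback sets out from 6 and comes back at 14. Ion 9 is generated in CH2Cl2 at or below room temperature in the presence of buta-1,3-diene. This much better π-nucleophile adds across one double bond through an allyl-stabilised cation and gives the 3-ethenylcyclobutaniminium triflate F1. Hydrolysis and DBU equilibration as in steps 4 and 5 give (2R,3S)-3-ethenyl-2-[4-(triisopropylsilyloxy)phenyl]cyclobutan-1-one F2. The peracid ring enlargement of step 6 should outrun epoxidation of a monosubstituted alkene and give (4S,5R)-4-ethenyl-5-[4-(triisopropylsilyloxy)phenyl]oxolan-2-one F3. Cleavage with OsO4 (cat.)–NaIO4 gives (2R,3R)-5-oxo-2-[4-(triisopropylsilyloxy)phenyl]oxolane-3-carbaldehyde F4. NaBH4 in cold ethanol with an acetic acid quench gives (4S,5R)-4-(hydroxymethyl)-5-[4-(triisopropylsilyloxy)phenyl]oxolan-2-one F5. This alcohol is silylated at once (TIPSCl, imidazole), before acyl transfer to the new hydroxyl can begin, to reach 14.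

2. Step 7. Simple diastereoselection at C7' may be poor, either because a closed metal-bridged transition state competes with the open one or because the aldolate equilibrates by retro-aldol before the quench. The fallback sets out from 14 and comes back at 17. The aldol is run without regard to C7' (LiN(SiMe3)2, THF, −78 °C). It gives 17 mixed with the anti aldol (3S,4S,5R)-3-[(R)-hydroxy(4-methoxyphenyl)methyl]-5-[4-(triisopropylsilyloxy)phenyl]-4-[(triisopropylsilyloxy)methyl]oxolan-2-one F6. The mixture is oxidised with Dess–Martin periodinane to the single β-keto lactone (3S,4S,5R)-3-(4-methoxybenzoyl)-5-[4-(triisopropylsilyloxy)phenyl]-4-[(triisopropylsilyloxy)methyl]oxolan-2-one F7, in which C4 is labile but rests trans to the C3 arm. Catalyst-controlled asymmetric transfer hydrogenation of Noyori type follows (RuCl[(S,S)-TsDPEN](p-cymene), HCO2H–Et3N). Its ligand delivers (S)-aryl carbinols and should return 17.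

3. Step 9. Sulfonylation may spill over to the two benzylic hydroxyls, with ionisation at the para-methoxybenzylic centre and scrambling of C7', or ring closure may lag behind chloride displacement of the sulfonate. The fallback sets out from 17 and comes back at 21. The C7' hydroxyl is masked first (TBSOTf, 2,6-lutidine) to give the C7' tert-butyldimethylsilyl ether of 17 F8, which also removes the retro-aldol pathway from the reduction. Reduction with iBu2AlH gives the 1,4-diol carrying the C7' silyl ether F9. Redox dehydration under Mitsunobu conditions (PPh3, DIAD) activates the primary hydroxyl and closes O1–C5 to give the C7' tert-butyldimethylsilyl ether of 20 F10. The fluoride treatment of step 10 then removes all three silyl groups and gives 21.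

**Further compounds**

F1 | step 4 | (2R,5R)-1-{(3S)-3-ethenyl-2-[4-(triisopropylsilyloxy)phenyl]cyclobutylidene}-2,5-dimethylpyrrolidinium triflate (C2 epimers) | C1C(=[N+]2[C@H](C)CC[C@H]2C)C(c3ccc(O[Si](C(C)C)(C(C)C)C(C)C)cc3)[C@@H]1C=C.[O-]S(=O)(=O)C(F)(F)F
F2 | step 4 | (2R,3S)-3-ethenyl-2-[4-(triisopropylsilyloxy)phenyl]cyclobutan-1-one | C1C(=O)[C@@H](c2ccc(O[Si](C(C)C)(C(C)C)C(C)C)cc2)[C@@H]1C=C
F3 | step 4 | (4S,5R)-4-ethenyl-5-[4-(triisopropylsilyloxy)phenyl]oxolan-2-one | C1C(=O)O[C@@H](c2ccc(O[Si](C(C)C)(C(C)C)C(C)C)cc2)[C@@H]1C=C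
F4 | step 4 | (2R,3R)-5-oxo-2-[4-(triisopropylsilyloxy)phenyl]oxolane-3-carbaldehyde | C1C(=O)O[C@@H](c2ccc(O[Si](C(C)C)(C(C)C)C(C)C)cc2)[C@@H]1C=O
F5 | step 4 | (4S,5R)-4-(hydroxymethyl)-5-[4-(triisopropylsilyloxy)phenyl]oxolan-2-one | C1C(=O)O[C@@H](c2ccc(O[Si](C(C)C)(C(C)C)C(C)C)cc2)[C@@H]1CO
F6 | step 7 | (3S,4S,5R)-3-[(R)-hydroxy(4-methoxyphenyl)methyl]-5-[4-(triisopropylsilyloxy)phenyl]-4-[(triisopropylsilyloxy)methyl]oxolan-2-one | COc1ccc([C@H](O)[C@H]2C(=O)O[C@@H](c3ccc(O[Si](C(C)C)(C(C)C)C(C)C)cc3)[C@@H]2CO[Si](C(C)C)(C(C)C)C(C)C)cc1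
F7 | step 7 | (3S,4S,5R)-3-(4-methoxybenzoyl)-5-[4-(triisopropylsilyloxy)phenyl]-4-[(triisopropylsilyloxy)methyl]oxolan-2-one | COc1ccc(C(=O)[C@H]2C(=O)O[C@@H](c3ccc(O[Si](C(C)C)(C(C)C)C(C)C)cc3)[C@@H]2CO[Si](C(C)C)(C(C)C)C(C)C)cc1
F8 | step 9 | (3S,4S,5R)-3-[(S)-(tert-butyldimethylsilyloxy)(4-methoxyphenyl)methyl]-5-[4-(triisopropylsilyloxy)phenyl]-4-[(triisopropylsilyloxy)methyl]oxolan-2-one | COc1ccc([C@@H](O[Si](C)(C)C(C)(C)C)[C@H]2C(=O)O[C@@H](c3ccc(O[Si](C(C)C)(C(C)C)C(C)C)cc3)[C@@H]2CO[Si](C(C)C)(C(C)C)C(C)C)cc1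
F9 | step 9 | (1R,2S,3R)-3-[(S)-(tert-butyldimethylsilyloxy)(4-methoxyphenyl)methyl]-1-[4-(triisopropylsilyloxy)phenyl]-2-[(triisopropylsilyloxy)methyl]butane-1,4-diol | COc1ccc([C@@H](O[Si](C)(C)C(C)(C)C)[C@@H](CO)[C@@H](CO[Si](C(C)C)(C(C)C)C(C)C)[C@@H](O)c2ccc(O[Si](C(C)C)(C(C)C)C(C)C)cc2)cc1
F10 | step 9 | (2R,3S,4R)-4-[(S)-(tert-butyldimethylsilyloxy)(4-methoxyphenyl)methyl]-2-[4-(triisopropylsilyloxy)phenyl]-3-[(triisopropylsilyloxy)methyl]oxolane | COc1ccc([C@@H](O[Si](C)(C)C(C)(C)C)[C@H]2CO[C@@H](c3ccc(O[Si](C(C)C)(C(C)C)C(C)C)cc3)[C@@H]2CO[Si](C(C)C)(C(C)C)C(C)C)cc1
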